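## Structural features

The target 15 is an open, non-fused array of three benzene rings joined by two methylene bridges. Ring A, in the middle, is a hexasubstituted acylphloroglucinol: C1 carries the (R)-2-methylbutanoyl group, C2, C4 and C6 carry hydroxyls, and C3 and C5 carry the bridges. Each bridge ends at C1 of one of two identical, fully substituted side rings (C2 OH, C3 CH3, C4 OCH3, C5 acetyl, C6 OH). The only stereocenter is the α-carbon of the ring A ketone; it has no stereogenic neighbour, but it is enolizable and must be kept away from hot acid and strong base. The fragile elements are the seven phenols (oxidation as phenoxides), the two diarylmethane bridges flanked by oxygen on both sides (cleavage by ipso protonation under acid or by o-quinone methide extrusion under base), and the methyl ethers next to the acetyl groups (cleavage by hard Lewis acids). The real difficulty is regiochemical: each side ring holds three oxygens of which only the one para to the bridge is methylated, and the bridges must be made between very electron-rich rings without oligomerization. Because the two arms are identical, every operation on them can be run in two directions at once. The feature exploited is that, once the two acetyl groups are removed, C5 of each side ring is the only aromatic C–H of the whole trimer; it lies ortho to the C6 oxygen and para to the C2 oxygen, so an acetyl group resting on a phenol oxygen can be moved to C5 with no regiochemical choice.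

## Logic of the disconnections

15 ⇒ 14. Five O–acetyl bonds are cut. The phenols stay masked until the last operation, so the oxidation-prone polyphenol exists only once. The forward step must be a base-catalysed transesterification mild enough to spare the bridges and the stereocenter.

14 ⇒ 13. The two side-ring C5–C(=O)CH3 bonds are cut and each acetyl group is returned to the C6 oxygen. C5 is the only unsubstituted aromatic carbon, and the acetyl groups to be moved are the protecting groups already present, so no carbon has to be brought in from outside. Each side ring loses one substituent and the late intermediate 13 is a simple peracetate. The forward step must move an acetyl group from O to C twice under a Lewis acid without ether cleavage, bridge scission or enolization at the stereocenter.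

13 ⇒ 12. Three O–acetyl bonds on ring A are cut. Ring A needs free hydroxyls to act as the nucleophile in the bridge-forming step but capped ones for the migration, where free ortho-hydroxyls would invite ipso protonation at the bridges. The forward step must acetylate hindered, ketone-chelated hydroxyls completely.

12 ⇒ 11 + 2 × 7. The ring A C3–CH2 and C5–CH2 bonds are cut. This is the convergent, two-directional cut. 11 has exactly two free ring carbons, both wanted. The bridge carbon travels with the side ring, so its position there is fixed beforehand. The acetates on 7 are the ones needed in 13, and they also make the side-ring C–H a poor nucleophile, so the electrophile should not alkylate itself or the product. The forward step must ionize a benzylic acetate cleanly and alkylate twice.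

11 ⇒ 8 + 9. The aryl–C(=O) bond is cut. The stereocenter is bought with 8, and the threefold symmetry of 9 allows only one mono-acylation product. The forward step (through 10) must avoid ketene formation and enolization.

7 ⇒ 5 ⇒ 4. The benzylic C–O acetate is traced to the formyl group, and two O–acetyl bonds are cut. The aldehyde carbon is the future bridge. The forward reduction (through 6) must not set off the acetyl shift, 1,4-elimination and over-reduction sequence typical of ortho-acyloxy benzaldehydes.

4 ⇒ 3. The O–CH3 bond is cut. Of the three hydroxyls of 3, only the one para to the formyl group is both the most acidic and free of a hydrogen bond to the carbonyl; the two ortho hydroxyls both stay as hydroxyls, so they need not be distinguished. The forward step must be a mono-methylation under limiting base.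

3 ⇒ 1. The aryl–CHO bond is cut. The two open carbons of 1 are equivalent, so formylation (through 2) has one possible outcome, and the ring methyl group is bought rather than made.

## Other disconnections considered

Alternative 1: The cut removes three bonds of each side ring (C1–C2, C2–C3, C5–C6), so both side rings are built de novo on a ring A core carrying two 3-(triisopropylsiloxy)prop-2-ynyl arms, the bis(siloxyalkyne) A2. Forward, heating A2 with two equivalents of 3-methoxy-4-methylcyclobut-2-en-1-one A1 would run the Danheiser benzannulation twice (electrocyclic opening to a vinylketene, [2+2] addition to the ynol ether, second opening, 6π closure, tautomerization) and give the bis-phenol A3.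
- In its favour: the three side-ring oxygens are differentiated from the start (C2 OH, C4 OMe, C6 silyl ether) and the methyl group is placed by the reagent. This regiocontrol equals that of the chosen plan and is better in that no selective O-methylation is needed. The annulation is thermal and neutral, which is better for the bridges than any Lewis acid, and no electron-rich arene has to be benzylated.
- Against it here: ring A must be carried as a tribenzyl ether with the ketone masked as a silylated carbinol, which adds an uncontrolled stereocenter next to the existing one and several redox and protecting-group steps. A1 and the siloxyalkynes each need their own multi-step preparation. A3 still has C5–H, so the acetyl groups must be introduced afterwards, by the same O-to-C migration or by direct acylation.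
- Comparison: it replaces steps 1–7, not step 8, so on mechanism the two plans are not rivals. On step economy it is clearly longer and ends with three kinds of protecting group to remove, against one in the chosen plan.

Alternative 2: The cut is at the ring A ends of both bridges (ring A C3–CH and C5–CH). Forward, the complete side ring would arrive as the benzylic methyl sulfoxide A4. Activation with Tf2O, capture of the sulfonium by a phenol oxygen of 11, deprotonation at the benzylic carbon and a [2,3]-sigmatropic shift of the aryloxysulfonium ylide (Gassman-type ortho-alkylation of a phenol), run twice, would give the bis(methylthio) trimer A5. Desulfurization (Raney Ni) and deacetylation would follow.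
- In its favour: the acetyl groups are in place before coupling, so the assembled trimer never meets a Lewis acid at elevated temperature. This is better than the chosen plan for late-stage bridge and stereocenter integrity. The C–C bond is delivered to the carbon ortho to the anchoring oxygen, and both free carbons of ring A are such positions, so regiocontrol is equal. The nucleophilicity of the side ring is irrelevant.
- Against it here: A4 has acidic benzylic hydrogens and a strongly stabilized benzylic cation, so ordinary Pummerer ionization and C–S heterolysis compete with O-capture. Two of the three ring A hydroxyls are chelated to the ketone and are poor nucleophiles toward sulfur, and the sequence must succeed twice on one ring. Each bridge carbon becomes a temporary stereocenter, so A5 would be a diastereomer mixture until sulfur is removed. The desulfurization must spare three aryl ketones.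
- Comparison: A4 needs the same aldehyde-derived benzylic carbon as 7 plus acetylation, thiolation and oxidation, so the plan is some steps longer. It moves the uncertainty from the last C–C bond formation (chosen plan) to the coupling itself.

Alternative 3: The cut is the ring A C1–C2 bond. Ring A is made last from an acyclic chain stored as the 4-hydroxy-2-pyrone A6, which already carries both benzyl-protected side arms on C3 and C5 and the (R)-3-methyl-2-oxopentyl chain on C6. Forward, Mg(OMe)2 in methanol would open A6 to the magnesium chelate of triketo ester A7. Claisen condensation of its C6 methylene onto the ester carbonyl (6-exo-trig at the ester carbon, then enolization) would close ring A and give A8.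
- In its favour: the hexasubstituted ring A arises in one step with both bridges attached. The bridge bonds come from enolate C-alkylation with a regiodefined benzylic halide, which is equal in regiocontrol and better in that no cation is generated next to an electron-rich arene. The conditions are mild and biomimetic.
- Against it here: the stereocenter lies α to a ketone of a 1,3,5-tricarbonyl chain and is exposed to methoxide throughout the cyclization, whereas in the chosen plan it sits on an aromatic ketone from step 5 onwards. The chelate must prefer Claisen over aldol closure (the aldol mode would give a resorcylate). The construction of A6 is long.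
- Comparison: A8 still needs four hydrogenolyses, a peracetylation and the same migration step to reach 14, so this plan competes only with steps 5 and 6 and replaces them by a much longer sequence. The chosen plan is shorter and safer for the stereocenter; the alternative is equal in regiocontrol of the bridges.

Key step: step 8

Remark: the single stereocenter is read from the target SMILES as R. 2,4,6-Trihydroxytoluene, anhydrous phloroglucinol and (R)-2-methylbutanoic acid are taken as commercial, so the side-ring methyl group is bought with 1 rather than introduced by C-methylation of a phenoxide.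

## Route

Step 1
Reactants: 1 2,4,6-trihydroxytoluene (2-methylbenzene-1,3,5-triol)
Product: 3 2,4,6-trihydroxy-3-methylbenzaldehyde, via aryl iminium chloride 2 (not isolated)
Conditions: POCl3, DMF, EtOAc, 0 °C → rt; then H2O, 60 °C
Reagents that add atoms: N,N-dimethylformamide, CN(C)C=O (formyl carbon; its NMe2 group stays only in 2); water, O (aldehyde oxygen); POCl3, O=P(Cl)(Cl)Cl (chloride of 2 only)
Why: Vilsmeier–Haack formylation of a phloroglucinol; the two free carbons of 1 are equivalent, the iminium salt 2 is deactivated toward a second formylation, and it is hydrolysed on aqueous work-up.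

Step 2
Reactants: 3 2,4,6-trihydroxy-3-methylbenzaldehyde
Product: 4 2,6-dihydroxy-4-methoxy-3-methylbenzaldehyde
Conditions: Me2SO4 (1.05 equiv), K2CO3 (1.05 equiv), acetone, 0 °C → rt
Reagents that add atoms: dimethyl sulfate, COS(=O)(=O)OC
Why: Williamson-type O-methylation under limiting base; the hydroxyl para to the formyl group is the most acidic and the only one not ortho to the carbonyl and its hydrogen bond, so its phenoxide should form and react first.

Step 3
Reactants: 4 2,6-dihydroxy-4-methoxy-3-methylbenzaldehyde
Product: 5 2-formyl-5-methoxy-4-methyl-1,3-phenylene diacetate
Conditions: Ac2O, pyridine, DMAP (cat.), CH2Cl2, 0 °C → rt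
Reagents that add atoms: acetic anhydride, CC(=O)OC(C)=O
Why: DMAP-catalysed O-acetylation; it installs the acetates that 13 needs, frees the aldehyde from chelation, and lowers the nucleophilicity of the ring C–H for the later coupling.

Step 4
Reactants: 5 2-formyl-5-methoxy-4-methyl-1,3-phenylene diacetate
Product: 7 2-(acetoxymethyl)-5-methoxy-4-methyl-1,3-phenylene diacetate, via benzylic alcohol 6 (not isolated)
Conditions: BH3·THF, THF, 0 °C; MeOH quench, concentrate; then Ac2O, pyridine, DMAP (cat.), CH2Cl2, rt
Reagents that add atoms: acetic anhydride, CC(=O)OC(C)=O
Why: Electrophilic borane reduces the aldehyde much faster than aryl esters and gives a neutral borate rather than a free alkoxide, which should avoid the ortho-acetyl shift, 1,4-elimination and over-reduction seen with basic hydrides; immediate acetylation of 6 gives the stable triacetate and corrects any acetyl shift.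

Step 5
Reactants: 8 (R)-2-methylbutanoic acid; 9 phloroglucinol (benzene-1,3,5-triol, anhydrous)
Product: 11 (2R)-2-methyl-1-(2,4,6-trihydroxyphenyl)butan-1-one, via acid chloride 10 (not isolated)
Conditions: (COCl)2, DMF (cat.), CH2Cl2, 0 °C → rt, concentrate; then 9, AlCl3, CH2Cl2–MeNO2, 0 °C → rt; aq HCl
Reagents that add atoms: oxalyl chloride, O=C(Cl)C(=O)Cl (chlorine of 10 only; none of its atoms remain in 11)
Why: Friedel–Crafts C-acylation of phloroglucinol; base-free formation of 10 and acylation at or below room temperature are chosen so that neither ketene formation nor enolization erodes the R stereocenter, which is carried over unchanged from 8.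

Step 6
Reactants: 11 (2R)-2-methyl-1-(2,4,6-trihydroxyphenyl)butan-1-one; 7 2-(acetoxymethyl)-5-methoxy-4-methyl-1,3-phenylene diacetate (2.2 equiv)
Product: 12 (2R)-1-{3,5-bis[(2,6-diacetoxy-4-methoxy-3-methylphenyl)methyl]-2,4,6-trihydroxyphenyl}-2-methylbutan-1-one
Conditions: Sc(OTf)3 (10 mol %), MeNO2, rt → 40 °C
Reagents that add atoms: none
Why: Lewis-acid-catalysed Friedel–Crafts benzylation with a benzylic acetate; ionization of 7 gives a para-methoxy-stabilized benzylic cation that is captured by the only two free carbons of ring A. The acetylated side ring is far less nucleophilic than the free triol ring A, so self-alkylation at its C–H should be suppressed, and O-alkylation is reversible under acid.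

Step 7
Reactants: 12 (2R)-1-{3,5-bis[(2,6-diacetoxy-4-methoxy-3-methylphenyl)methyl]-2,4,6-trihydroxyphenyl}-2-methylbutan-1-one
Product: 13 (2R)-1-{2,4,6-triacetoxy-3,5-bis[(2,6-diacetoxy-4-methoxy-3-methylphenyl)methyl]phenyl}-2-methylbutan-1-one (heptaacetate)
Conditions: Ac2O, pyridine, DMAP (cat.), rt → 40 °C
Reagents that add atoms: acetic anhydride, CC(=O)OC(C)=O
Why: DMAP-catalysed acetylation of the three hindered, chelated ring A hydroxyls; it also restores any side-ring acetate lost in step 6, and pyridine is too weak a base to remove the tertiary α-hydrogen.

Step 8
Reactants: 13 (2R)-1-{2,4,6-triacetoxy-3,5-bis[(2,6-diacetoxy-4-methoxy-3-methylphenyl)methyl]phenyl}-2-methylbutan-1-one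
Product: 14 (2R)-1-{2,4,6-triacetoxy-3,5-bis[(2-acetoxy-5-acetyl-6-hydroxy-4-methoxy-3-methylphenyl)methyl]phenyl}-2-methylbutan-1-one (pentaacetate; side-ring numbering as in the text)
Conditions: BF3·OEt2 (excess), ClCH2CH2Cl, 60 °C; then aq NaHCO3
Reagents that add atoms: none
Why: Fries rearrangement run in two directions: BF3 binds the carbonyl oxygen of the C6–O acetate of a side ring, the aryl O–acyl bond ionizes to a tight boron phenoxide/acylium pair, and the acylium attacks C5, which is ortho to that oxygen, ortho to the C4 methoxy donor and para to the C2 oxygen; loss of the C5 proton restores the arene, and the new o-hydroxy ketone stays boron-chelated until work-up. The closest known reaction type is the Lewis-acid Fries rearrangement of phloroglucinol ether acetates such as 3,5-dimethoxyphenyl acetate, where the acyl group also enters a position flanked by two oxygens. No ring is closed and no stereocenter is created. The selectivity needed is positional, and the substrate secures it: ring A is hexasubstituted and each side ring has one C–H, so an ortho shift from C6–O, a para shift from C2–O or intermolecular transfer from any other acetate can only end at C5, and the number of acetyl groups is conserved. Chemoselectivity rests on the fully acetylated phenols, which make both ends of each bridge poor sites for ipso protonation, and on BF3, which does not cleave aryl methyl ethers. The R stereocenter is not involved; the twisted, di-ortho-substituted aryl ketone is a poor ligand for boron, and the moderate temperature limits enolization. Any isomer that keeps its residual acetates on other oxygens converges on 15 in step 9.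

Step 9
Reactants: 14 (2R)-1-{2,4,6-triacetoxy-3,5-bis[(2-acetoxy-5-acetyl-6-hydroxy-4-methoxy-3-methylphenyl)methyl]phenyl}-2-methylbutan-1-one
Product: 15 (2R)-1-{3,5-bis[(3-acetyl-2,6-dihydroxy-4-methoxy-5-methylphenyl)methyl]-2,4,6-trihydroxyphenyl}-2-methylbutan-1-one (CNP0201397.1)
Conditions: K2CO3, MeOH (degassed), 0 °C → rt, Ar; then aq HCl to pH 4
Reagents that add atoms: none
Why: Base-catalysed transesterification of the five aryl acetates to methyl acetate; the phenoxides released ortho to the ketones turn them into vinylogous carboxylates that resist enolization, and low temperature with exclusion of air protects the bridges and the polyphenol.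

## Compound list

1 | 2,4,6-trihydroxytoluene (2-methylbenzene-1,3,5-triol) | Cc1c(O)cc(O)cc1O | starting material
2 | N-[(2,4,6-trihydroxy-3-methylphenyl)methylidene]-N-methylmethanaminium chloride | C[N+](C)=Cc1c(O)cc(O)c(C)c1O.[Cl-] | intermediate
3 | 2,4,6-trihydroxy-3-methylbenzaldehyde | O=Cc1c(O)cc(O)c(C)c1O | intermediate
4 | 2,6-dihydroxy-4-methoxy-3-methylbenzaldehyde | O=Cc1c(O)cc(OC)c(C)c1O | intermediate
5 | 2-formyl-5-methoxy-4-methyl-1,3-phenylene diacetate | O=Cc1c(OC(C)=O)cc(OC)c(C)c1OC(C)=O | intermediate
6 | 2-(hydroxymethyl)-5-methoxy-4-methyl-1,3-phenylene diacetate | OCc1c(OC(C)=O)cc(OC)c(C)c1OC(C)=O | intermediate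
7 | 2-(acetoxymethyl)-5-methoxy-4-methyl-1,3-phenylene diacetate | CC(=O)OCc1c(OC(C)=O)cc(OC)c(C)c1OC(C)=O | intermediate
8 | (R)-2-methylbutanoic acid | CC[C@@H](C)C(=O)O | starting material
9 | phloroglucinol (benzene-1,3,5-triol) | Oc1cc(O)cc(O)c1 | starting material
10 | (R)-2-methylbutanoyl chloride | CC[C@@H](C)C(=O)Cl | intermediate
11 | (2R)-2-methyl-1-(2,4,6-trihydroxyphenyl)butan-1-one | CC[C@@H](C)C(=O)c1c(O)cc(O)cc1O | intermediate
12 | (2R)-1-{3,5-bis[(2,6-diacetoxy-4-methoxy-3-methylphenyl)methyl]-2,4,6-trihydroxyphenyl}-2-methylbutan-1-one | CC[C@@H](C)C(=O)c1c(O)c(Cc2c(OC(C)=O)c(C)c(OC)cc2OC(C)=O)c(O)c(Cc2c(OC(C)=O)c(C)c(OC)cc2OC(C)=O)c1O | intermediate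
13 | (2R)-1-{2,4,6-triacetoxy-3,5-bis[(2,6-diacetoxy-4-methoxy-3-methylphenyl)methyl]phenyl}-2-methylbutan-1-one | CC[C@@H](C)C(=O)c1c(OC(C)=O)c(Cc2c(OC(C)=O)c(C)c(OC)cc2OC(C)=O)c(OC(C)=O)c(Cc2c(OC(C)=O)c(C)c(OC)cc2OC(C)=O)c1OC(C)=O | intermediate
14 | (2R)-1-{2,4,6-triacetoxy-3,5-bis[(2-acetoxy-5-acetyl-6-hydroxy-4-methoxy-3-methylphenyl)methyl]phenyl}-2-methylbutan-1-one | CC[C@@H](C)C(=O)c1c(OC(C)=O)c(Cc2c(OC(C)=O)c(C)c(OC)c(C(C)=O)c2O)c(OC(C)=O)c(Cc2c(OC(C)=O)c(C)c(OC)c(C(C)=O)c2O)c1OC(C)=O | intermediate
15 | (2R)-1-{3,5-bis[(3-acetyl-2,6-dihydroxy-4-methoxy-5-methylphenyl)methyl]-2,4,6-trihydroxyphenyl}-2-methylbutan-1-one | CC[C@@H](C)C(=O)c1c(O)c(Cc2c(O)c(C)c(OC)c(C(C)=O)c2O)c(O)c(Cc2c(O)c(C)c(OC)c(C(C)=O)c2O)c1O | target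

## Step count and least certain steps

Total step count: 9. Longest linear sequence: 8 steps (steps 1, 2, 3, 4, 6, 7, 8, 9, from 1 to 15); step 5 is the side branch.

Step 8 (key step). The most likely failures are a stalled second migration, acid-induced scission or scrambling of the diarylmethane bridges, further acyl transfer onto the methyl group of the new ketone, and erosion of the stereocenter by Lewis-acid enolization; all grow with temperature, which the modest activation of C5 may force upward. Catalytic Sc(OTf)3 in MeNO2 is the milder variant of the same reaction. The fallback changes the approach to a direct C-acylation of the free phenol at low temperature. It sets out from 12: methanolysis (K2CO3, MeOH, 0 °C) would give the heptaphenol F1, in which the side rings are phloroglucinol monomethyl ethers. Houben–Hoesch reaction with MeCN (ZnCl2, HCl, Et2O, 0 °C) would then acylate the only free carbon of each side ring to the bis(ketiminium chloride) F2, and hydrolysis in warm water would return to the route at 15.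

Step 6. The most likely failures are slow ionization of the benzylic acetate, which is flanked by two acetoxy groups, stalling after the first benzylation for steric reasons, and transfer of acetyl groups from the side ring to ring A oxygens, which would release nucleophilic side-ring phenols and open the way to self-alkylation. The fallback replaces the cationic alkylation by a conjugate addition. It sets out from 7 and 11 with K2CO3 in MeOH–THF (0 °C → rt): methanolysis of a phenolic acetate of 7 and 1,4-elimination of the benzylic acetate would give the o-quinone methide F3 (not isolated), to which the phloroglucinate of 11 should add through C3 and then C5. With complete deacetylation this leads to the heptaphenol F1 (the compound of the fallback for step 8), and peracetylation (Ac2O, pyridine, DMAP) returns to the route at 13.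

Step 4. The most likely failure is migration of an ortho acetyl group to the new benzylic oxygen, followed by 1,4-elimination and a second hydride delivery that reduces the bridge carbon to a methyl group; slow reduction of the aryl acetates by excess borane is the other risk. The fallback avoids reducing a carbonyl next to aryl acetates. It sets out from 4: reductive amination with morpholine (NaBH(OAc)3, ClCH2CH2Cl, rt) would give the phenolic Mannich base F4, and acetolysis in Ac2O at reflux (the known conversion of phenolic Mannich bases into o-acetoxybenzyl acetates) would return to the route at 7, bypassing 5 and 6.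

Step 2. The most likely failure is poor site selectivity of the methylation (reaction at an ortho hydroxyl or twice), because the acidity difference between the hydroxyls is modest. The fallback replaces selective alkylation by selective dealkylation. It sets out from 3: exhaustive methylation (Me2SO4 excess, K2CO3, acetone, reflux) would give 2,4,6-trimethoxy-3-methylbenzaldehyde F5, and AlCl3 (excess, CH2Cl2, reflux) would cleave only the two methoxy groups ortho to the formyl group through the aluminium chelate, returning to the route at 4.

Step 5. The most likely failure is partial racemization, through ketene formation from 10 or enolization of the AlCl3-bound ketone; a second acylation is the minor risk. The fallback forms the aryl ketone by organometallic addition. It sets out from 8 and 9: 8 would be converted into the Weinreb amide F6 (MeNHOMe·HCl, EDC·HCl, i-Pr2NEt, CH2Cl2) and 9 into 1,3,5-tris(methoxymethoxy)benzene F7 (MOMCl, i-Pr2NEt, CH2Cl2). Lithiation of F7 (n-BuLi, THF, 0 °C) would give the aryllithium F8 (not isolated), whose addition to F6 at −78 °C would give the tris(methoxymethyl) ether ketone F9 through a stable tetrahedral adduct. Acetal cleavage (HCl, MeOH, 40 °C) returns to the route at 11.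

## Further compounds

F1 | step 8 | (2R)-1-{3,5-bis[(2,6-dihydroxy-4-methoxy-3-methylphenyl)methyl]-2,4,6-trihydroxyphenyl}-2-methylbutan-1-one (heptaphenol) | CC[C@@H](C)C(=O)c1c(O)c(Cc2c(O)c(C)c(OC)cc2O)c(O)c(Cc2c(O)c(C)c(OC)cc2O)c1O
F2 | step 8 | bis(ketiminium chloride) of 15 (both side-ring acetyl groups as C(CH3)=NH2+ Cl−) | CC[C@@H](C)C(=O)c1c(O)c(Cc2c(O)c(C)c(OC)c(C(C)=[NH2+])c2O)c(O)c(Cc2c(O)c(C)c(OC)c(C(C)=[NH2+])c2O)c1O.[Cl-].[Cl-]
F3 | step 6 | 5-hydroxy-3-methoxy-4-methyl-6-methylidenecyclohexa-2,4-dien-1-one (o-quinone methide) | C=C1C(=O)C=C(OC)C(C)=C1O
F4 | step 4 | 5-methoxy-4-methyl-2-(morpholin-4-ylmethyl)benzene-1,3-diol (Mannich base) | Cc1c(O)c(CN2CCOCC2)c(O)cc1OC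
F5 | step 2 | 2,4,6-trimethoxy-3-methylbenzaldehyde | O=Cc1c(OC)cc(OC)c(C)c1OC
F6 | step 5 | (2R)-N-methoxy-N,2-dimethylbutanamide (Weinreb amide) | CC[C@@H](C)C(=O)N(C)OC
F7 | step 5 | 1,3,5-tris(methoxymethoxy)benzene | COCOc1cc(OCOC)cc(OCOC)c1
F8 | step 5 | [2,4,6-tris(methoxymethoxy)phenyl]lithium | [Li]c1c(OCOC)cc(OCOC)cc1OCOC
F9 | step 5 | (2R)-2-methyl-1-[2,4,6-tris(methoxymethoxy)phenyl]butan-1-one | CC[C@@H](C)C(=O)c1c(OCOC)cc(OCOC)cc1OCOC
A1 | alternative 1 | 3-methoxy-4-methylcyclobut-2-en-1-one | COC1=CC(=O)C1C
A2 | alternative 1 | ring A bis(siloxyalkyne): 1,3,5-tris(benzyloxy)-2-[(2R)-1-(tert-butyldimethylsiloxy)-2-methylbutyl]-4,6-bis[3-(triisopropylsiloxy)prop-2-ynyl]benzene | CC[C@@H](C)C(O[Si](C)(C)C(C)(C)C)c1c(OCc2ccccc2)c(CC#CO[Si](C(C)C)(C(C)C)C(C)C)c(OCc2ccccc2)c(CC#CO[Si](C(C)C)(C(C)C)C(C)C)c1OCc1ccccc1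
A3 | alternative 1 | protected trimer with both side rings formed (C2 OH, C3 methyl, C4 OMe, C5 H, C6 triisopropylsilyl ether) | CC[C@@H](C)C(O[Si](C)(C)C(C)(C)C)c1c(OCc2ccccc2)c(Cc2c(O)c(C)c(OC)cc2O[Si](C(C)C)(C(C)C)C(C)C)c(OCc2ccccc2)c(Cc2c(O)c(C)c(OC)cc2O[Si](C(C)C)(C(C)C)C(C)C)c1OCc1ccccc1
A4 | alternative 2 | 4-acetyl-5-methoxy-6-methyl-2-[(methanesulfinyl)methyl]-1,3-phenylene diacetate | CS(=O)Cc1c(OC(C)=O)c(C)c(OC)c(C(C)=O)c1OC(C)=O
A5 | alternative 2 | trimer with a methylthio group on each bridge carbon and side-ring phenols as acetates | CC[C@@H](C)C(=O)c1c(O)c(C(SC)c2c(OC(C)=O)c(C)c(OC)c(C(C)=O)c2OC(C)=O)c(O)c(C(SC)c2c(OC(C)=O)c(C)c(OC)c(C(C)=O)c2OC(C)=O)c1O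
A6 | alternative 3 | 3,5-bis{[2,6-bis(benzyloxy)-4-methoxy-3-methylphenyl]methyl}-4-hydroxy-6-[(3R)-3-methyl-2-oxopentyl]-2H-pyran-2-one | CC[C@@H](C)C(=O)Cc1oc(=O)c(Cc2c(OCc3ccccc3)c(C)c(OC)cc2OCc2ccccc2)c(O)c1Cc1c(OCc2ccccc2)c(C)c(OC)cc1OCc1ccccc1
A7 | alternative 3 | methyl (8R)-2,4-bis{[2,6-bis(benzyloxy)-4-methoxy-3-methylphenyl]methyl}-8-methyl-3,5,7-trioxodecanoate | CC[C@@H](C)C(=O)CC(=O)C(Cc1c(OCc2ccccc2)c(C)c(OC)cc1OCc1ccccc1)C(=O)C(Cc1c(OCc2ccccc2)c(C)c(OC)cc1OCc1ccccc1)C(=O)OC
A8 | alternative 3 | (2R)-1-{3,5-bis{[2,6-bis(benzyloxy)-4-methoxy-3-methylphenyl]methyl}-2,4,6-trihydroxyphenyl}-2-methylbutan-1-one | CC[C@@H](C)C(=O)c1c(O)c(Cc2c(OCc3ccccc3)c(C)c(OC)cc2OCc2ccccc2)c(O)c(Cc2c(OCc3ccccc3)c(C)c(OC)cc2OCc2ccccc2)c1O
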